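## Analysis of the target

The target (26) is a germacrane: a ten-membered carbocycle C1–C10 with an E-trisubstituted C1=C10 alkene bearing the C10 methyl, a trans C4–C5 epoxide bearing the C4 methyl, and a contiguous stereotetrad C6 (OAc), C7 (isopropyl), C8 (O-tigloyl), C9 (free OH). The configuration read from the structure is 4R,5R,6S,7S,8S,9R. If C5–C10 are folded into a chair six-ring, the C6 oxygen and the C7 isopropyl lie on one face and the C8 and C9 oxygens on the other. The epoxide oxygen is threo to the C6 oxygen, which is the outer face of an E-C4=C5 bond in the conformer that has H6 eclipsing the C4 methyl. Sensitive features are the epoxide facing the C1=C10 alkene across the ring (acid-induced transannular cyclisation), three acylable oxygens in a row (acyl migration), the isomerisable tiglate, and the 1(10),4-diene stage, which can undergo Cope rearrangement on heating. The difficulty is the medium ring with two geometrically defined trisubstituted π-bonds together with four contiguous stereocentres carrying three differently substituted oxygens. The strategy rests on this feature: C1=C10 and C4=C5 flank the C2–C3 bridge, so C1–C4 is a latent butadiene whose termini carry C10 and C5. Joining C5 to C10 gives a hexalin in which ring A (C1, C2, C3, C4, C5, C10) is a cyclohexa-1,3-diene and ring B (C5–C10) holds the whole stereotetrad on a rigid chair.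

## Retrosynthetic reasoning

**Acyl and silyl groups (26 back to 22).** The C9 silyl ether of 25 is removed last, so the allylic C9 hydroxyl is never free while oxidants or acylating agents are present. The tiglate is attached to the C8 hydroxyl of 24, which is released selectively from the more labile triethylsilyl ether of 23. The acetate goes onto C6 of 22 only after the C6 hydroxyl has done its job in the epoxidation. Cutting the three O–acyl and O–Si bonds in this order keeps C6, C8 and C9 distinguishable at every stage.

**Epoxide (22 back to 21).** The C4–O and C5–O bonds are cut to give the E-C4=C5 alkene of 21. The free C6 hydroxyl is the only hydroxyl in 21. It sits on the outer face of that alkene and directs the oxidant there. The C1=C10 alkene is flanked by a silyl ether and is not directed.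

**Surplus alkene (21 back to 20).** Two hydrogens are removed from C2–C3 to give the cis C2=C3 bond of triene 20. Forward, a concerted syn hydrogen transfer has to pick the only disubstituted alkene out of three.

**Key disconnection (20 back to 19).** The C5–C10 σ-bond is restored at the cost of the C1=C10 and C4=C5 π-bonds, giving the trans-fused hexalin 19. This is the place to cut because the bond lies across the ring: the ten-ring is then never closed but released from two six-rings. The trans ring fusion translates into the E geometry of both new alkenes, and C6–C9 become substituents of a chair.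

**Ring A diene (19 back to 15).** The C3–H bond of the diene is traced to a C3–O bond: dienyl triflate 17 from the cross-conjugated enolate of enone 16, which is the silylated form of 15. C4–H is the only acidic hydrogen of that enone, so the diene position is unambiguous.

**C6 oxygen and ring fusion (15 back to 12).** The C6–OH bond comes from a C6 ketone (14), which also makes C5 epimerisable. The ketone comes from ene-dione 13 by reduction of C4=C5, and 13 from dienone 12 by oxidation of C6, the only CH2 at its γ-position. One carbonyl thus delivers the oxygen, the trans fusion and, by hydride attack away from the axial C10 methyl, the axial C6 alcohol.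

**C8 and C9 oxygens (12 back to 9).** Both C–O bonds are cut at once to the C8=C9 alkene of 9. The cis-diol 10 forms on the face away from the C10 methyl and the C7 isopropyl. Its two hydroxyls differ enough in hindrance (C9 is neopentyl) to be silylated in sequence (11, 12).

**Unsaturation (9 back to 5).** The two ring A alkenes of 9 are removed to ketone 8. The C8=C9 alkene is traced through enol triflate 6 to the C9 ketone of 5, whose ring A carbonyl is masked as the silyl enol ether.

**Decalin (5 back to 2 and 4).** The C10–C1 and C5–C4 bonds are cut in a Diels–Alder sense to enone 2 and diene 4. The diene brings the C4 methyl, so no enolate methylation is needed in the presence of the C9 ketone. The isopropyl stereocentre of 2 dictates the face and hence C10.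

**Starting materials (2 back to 1, 4 back to 3).** Enone 2 is the isopropenyl-saturated form of 1, and 4 is the silyl dienol ether of 3.

## Alternatives that were turned down

**Alternative 1:** The disconnection is the C8–C9 bond, which opens the ring to the acyclic dialdehyde A2. In the forward step SmI2 reduces the C9 enal and the C8 aldehyde to ketyls that couple, closing the ten-ring and creating both carbinol centres of diol A1.
- For: the ring is formed last from a convergently assembled chain, one step makes a C–C bond and two stereocentres, no photochemistry is involved, and A1 is a single acylation from 26.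
- Against: the closure pays the full entropic and transannular cost of a ten-ring. The enal ketyl is an allyl-type radical anion that can also couple through C1. The C6 acetate is β to the C8 ketyl and can be expelled. The C8/C9 configuration must come from a flexible medium-ring transition state. The two hydroxyls of A1 emerge undifferentiated, so tigloylation at C8 only would rest on a small steric difference. A2 must already carry the epoxide and three stereocentres made by acyclic control.
- Comparison: this alternative is stronger on convergence and on the number of steps after ring formation. The chosen strategy offers a ring that appears without a closure event, fixed alkene geometry, and a chair in which C8 and C9 are told apart by hindrance.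

**Alternative 2:** The disconnection reconnects the C1≡C10 alkyne and the C6 ketone of cyclodecynone A3 through a C1–C6 bond, giving the bicyclic epoxy ketone A4. In the forward step p-toluenesulfonylhydrazide and acetic acid form the hydrazone of A4, which fragments with loss of nitrogen and sulfinate to A3.
- For: the fragmentation is thermal and irreversible, needs no closure entropy, is well established for medium-ring alkynones, and gives a product that is not thermally fragile.
- Against: C10 carries no methyl after the fragmentation, so a regio- and E-selective carbometallation of a strained cyclodecyne next to the C9 silyloxy carbon is required. The C6 ketone must be reduced with facial control on the flexible ring. The acetonide must be exchanged for the trans epoxide with inversion at one carbon. The PMB ether must be exchanged for the tiglate. A4 itself needs a tetrasubstituted ring-fusion epoxide in a heavily oxygenated decalin.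
- Comparison: this alternative is stronger on irreversibility and scalability of the key event. The chosen strategy offers both trisubstituted π-bonds, both methyl groups and the C6 alcohol in place and correctly configured at the moment the ring appears.

**Alternative 3:** The disconnection cuts C2–C3 and restores C5–C10, leading to the divinylcyclohexanol A6. In the forward step KH and 18-crown-6 form the C10 alkoxide, a chair [3,3] shift gives the (E,E)-cyclodecadienyl enolate, and N-phenyltriflimide traps it as triflate A5.
- For: it is the closest relative of the chosen route. The same σ-bond is broken, there is no closure entropy, the enolate makes it irreversible, the chair gives E,E geometry, and the 1(10),4-diene is obtained directly with no surplus alkene and no photostationary state.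
- Against: the C10 methyl must be added afterwards by cross-coupling of a hindered cyclodecadienyl triflate. Before trapping, the enolate sits next to the C9 and C8 alkoxy carbons, so equilibration and β-elimination are possible. A6 has six contiguous stereocentres on one ring, including a tertiary carbinol made by vinyl addition trans to its neighbour. Two arylmethyl ethers must be removed late from an epoxy-germacrene.
- Comparison: this alternative is stronger on directness and thermal irreversibility. The chosen strategy offers a precursor whose ring A comes from one cycloaddition on a chiral-pool enone, with every carbon including both methyls present before the ring opens, and ring B stereochemistry set on a rigid decalin.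

Key step: step 16

**Remarks on the chemistry**
- The decalins are numbered as eudesmanes (ring A = C1–C5 and C10, ring B = C5–C10), which coincides with the germacrane numbering of 26. α/β give relative configuration only, β being the face of the C10 methyl; the absolute configuration is that of the SMILES strings.
- TBS = tert-butyldimethylsilyl, TES = triethylsilyl, TMS = trimethylsilyl.
- The C4 methyl of 5–8 and 14–16, and of the fallback compounds F1, F2, F3, F4 and F5, is written as the expected major epimer. Its configuration is of no consequence, since C4 becomes sp2 in steps 6 and 14.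
- Diene 4 is prepared from 3 and not assumed to be purchasable.

## Steps

Step 1
Reactants: 1 (R)-(−)-carvone
Product: 2 (R)-carvotanacetone
Conditions: H2 (1 atm), RhCl(PPh3)3 (cat.), benzene, rt
Reagents that add atoms: none
Why: Homogeneous hydrogenation with RhCl(PPh3)3 saturates the unhindered 1,1-disubstituted isopropenyl alkene and should leave the trisubstituted conjugated enone alone; the stereocentre is not touched.

Step 2
Reactants: 3 pent-1-en-3-one
Product: 4 (Z)-3-(tert-butyldimethylsilyloxy)penta-1,3-diene
Conditions: TBSOTf, Et3N, Et2O, 0 °C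
Reagents that add atoms: tert-butyldimethylsilyl trifluoromethanesulfonate, CC(C)(C)[Si](C)(C)OS(=O)(=O)C(F)(F)F
Why: Soft enolisation and O-silylation of the ethyl ketone should give the Z silyl dienol ether, whose methyl group points outward so that the s-cis diene is reactive.

Step 3
Reactants: 2 (R)-carvotanacetone; 4 (Z)-3-(tert-butyldimethylsilyloxy)penta-1,3-diene
Product: 5 cis-fused 3-(tert-butyldimethylsilyloxy)-5βH-eudesm-2-en-9-one (4α-methyl, 7β-isopropyl, 10β-methyl)
Conditions: EtAlCl2 (0.3 equiv), toluene, −78 → −20 °C; pyridine quench
Reagents that add atoms: none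
Why: Lewis-acid Diels–Alder reaction of a 2-methylcyclohexenone with a 2-silyloxy diene; the methyl-bearing enol-ether terminus of 4 bonds to the enone β-carbon (C5) and the CH2 terminus to the α-carbon (C10). The diene adds to the face opposite the isopropyl group, which sets the C10 methyl cis to the isopropyl and gives the cis ring fusion; endo addition places the C4 methyl α.

Step 4
Reactants: 5 cis-fused 3-(tert-butyldimethylsilyloxy)-5βH-eudesm-2-en-9-one
Product: 6 3-(tert-butyldimethylsilyloxy)-5βH-eudesma-2,8-dien-9-yl trifluoromethanesulfonate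
Conditions: KN(SiMe3)2, THF, −78 °C; PhNTf2, −78 → 0 °C
Reagents that add atoms: N-phenylbis(trifluoromethanesulfonimide), O=S(=O)(N(c1ccccc1)S(=O)(=O)C(F)(F)F)C(F)(F)F
Why: Enol triflate formation; the C9 ketone can enolise only toward C8 because C10 is quaternary, and the ring A carbonyl is masked as the silyl enol ether, so a single enolate is O-sulfonylated.

Step 5
Reactants: 6 3-(tert-butyldimethylsilyloxy)-5βH-eudesma-2,8-dien-9-yl trifluoromethanesulfonate
Product: 8 cis-fused 5βH-eudesm-8-en-3-one, via silyl enol ether 7 (not isolated)
Conditions: Pd(OAc)2 (cat.), PPh3, HCO2H, Bu3N, DMF, 60 °C; then 1 M HCl, THF, rt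
Reagents that add atoms: none
Why: Palladium-catalysed formate reduction of a vinyl triflate (oxidative addition to zerovalent palladium, decarboxylation of formate to a palladium hydride, reductive elimination) gives the C8=C9 alkene; aqueous acid then hydrolyses the silyl enol ether to the C3 ketone.

Step 6
Reactants: 8 cis-fused 5βH-eudesm-8-en-3-one
Product: 9 eudesma-1,4,8-trien-3-one (7β-isopropyl, 10β-methyl)
Conditions: IBX (2.5–3.5 equiv), DMSO, 70 °C
Reagents that add atoms: none
Why: IBX dehydrogenation of a ketone on both α,β-sides gives the cross-conjugated dienone, and the quaternary C10 rules out aromatisation. The step removes the C4 and C5 stereocentres, so the cis fusion of the cycloadduct no longer matters, and it places C6 at the γ-position.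

Step 7
Reactants: 9 eudesma-1,4,8-trien-3-one
Product: 10 8α,9α-dihydroxyeudesma-1,4-dien-3-one
Conditions: OsO4 (cat.), NMO, acetone–H2O, 0 °C → rt
Reagents that add atoms: osmium tetroxide, O=[Os](=O)(=O)=O; N-methylmorpholine N-oxide, C[N+]1([O-])CCOCC1; water, O
Why: Catalytic syn-dihydroxylation picks the isolated electron-rich C8=C9 alkene over the two electron-poor dienone alkenes. OsO4 adds to the α-face, anti to both allylic β-substituents (C10 methyl and C7 isopropyl), which sets C8 and C9 as the cis-diol trans to the methyl.

Step 8
Reactants: 10 8α,9α-dihydroxyeudesma-1,4-dien-3-one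
Product: 11 9α-hydroxy-8α-(triethylsilyloxy)eudesma-1,4-dien-3-one
Conditions: TESCl (1.1 equiv), imidazole, DMF, 0 °C
Reagents that add atoms: chlorotriethylsilane, CC[Si](Cl)(CC)CC
Why: Selective silylation; the C9 hydroxyl is axial and neopentyl (next to quaternary C10), so the equatorial C8 hydroxyl should react first.

Step 9
Reactants: 11 9α-hydroxy-8α-(triethylsilyloxy)eudesma-1,4-dien-3-one
Product: 12 9α-(tert-butyldimethylsilyloxy)-8α-(triethylsilyloxy)eudesma-1,4-dien-3-one
Conditions: TBSOTf, 2,6-lutidine, CH2Cl2, 0 °C → rt
Reagents that add atoms: tert-butyldimethylsilyl trifluoromethanesulfonate, CC(C)(C)[Si](C)(C)OS(=O)(=O)C(F)(F)F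
Why: The silyl triflate is reactive enough for the hindered C9 hydroxyl; the more robust silyl group goes onto the oxygen that must stay protected longest.

Step 10
Reactants: 12 9α-(tert-butyldimethylsilyloxy)-8α-(triethylsilyloxy)eudesma-1,4-dien-3-one
Product: 13 9α-(tert-butyldimethylsilyloxy)-8α-(triethylsilyloxy)eudesma-1,4-diene-3,6-dione
Conditions: Rh2(cap)4 (1 mol %; cap = caprolactamate), t-BuOOH (70% aq.), NaHCO3, CH2Cl2, rt
Reagents that add atoms: tert-butyl hydroperoxide, CC(C)(C)OO
Why: Dirhodium-caprolactamate-catalysed allylic oxidation of an enone at its γ-position; tert-butylperoxyl radicals abstract hydrogen from C6, the only CH2 that is allylic to C4=C5 and vinylogous to the carbonyl, and the mixed peroxide collapses to the ketone (ene-dione formation).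

Step 11
Reactants: 13 9α-(tert-butyldimethylsilyloxy)-8α-(triethylsilyloxy)eudesma-1,4-diene-3,6-dione
Product: 14 trans-fused 9α-(tert-butyldimethylsilyloxy)-8α-(triethylsilyloxy)-5αH-eudesm-1-ene-3,6-dione (4α-methyl)
Conditions: Zn, AcOH, THF, 0 °C → rt
Reagents that add atoms: none
Why: Zinc/acetic acid reduction of a 2-ene-1,4-dione to the saturated 1,4-dione; two-electron transfer gives the C3,C6-dienediol, which ketonises by protonation at C4 and C5, so the cross-conjugated C1=C2 bond should survive. C5 is protonated axially from the α-face and remains epimerisable through the C6 enol, so the more stable trans fusion (H5 anti to the C10 methyl) should result, with the C7 isopropyl equatorial.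

Step 12
Reactants: 14 trans-fused 9α-(tert-butyldimethylsilyloxy)-8α-(triethylsilyloxy)-5αH-eudesm-1-ene-3,6-dione
Product: 15 9α-(tert-butyldimethylsilyloxy)-6β-hydroxy-8α-(triethylsilyloxy)-5αH-eudesm-1-en-3-one
Conditions: NaBH4, MeOH–CH2Cl2, −78 → −40 °C
Reagents that add atoms: none
Why: At low temperature borohydride reduces a saturated ketone faster than a conjugated enone. The axial C10 methyl blocks the β-face of C6, so hydride should enter from the α-face and give the axial 6β-alcohol.

Step 13
Reactants: 15 9α-(tert-butyldimethylsilyloxy)-6β-hydroxy-8α-(triethylsilyloxy)-5αH-eudesm-1-en-3-one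
Product: 16 9α-(tert-butyldimethylsilyloxy)-8α-(triethylsilyloxy)-6β-(trimethylsilyloxy)-5αH-eudesm-1-en-3-one
Conditions: 1-(trimethylsilyl)imidazole, CH2Cl2, rt
Reagents that add atoms: 1-(trimethylsilyl)imidazole, C[Si](C)(C)n1ccnc1
Why: Neutral silylation caps the C6 hydroxyl with the most labile silyl group, so that no alkoxide competes in the enolate triflation and the group can be removed later without touching the other two silyl ethers.

Step 14
Reactants: 16 9α-(tert-butyldimethylsilyloxy)-8α-(triethylsilyloxy)-6β-(trimethylsilyloxy)-5αH-eudesm-1-en-3-one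
Product: 17 9α-(tert-butyldimethylsilyloxy)-8α-(triethylsilyloxy)-6β-(trimethylsilyloxy)-5αH-eudesma-1,3-dien-3-yl trifluoromethanesulfonate
Conditions: KN(SiMe3)2, THF, −78 °C; PhNTf2, −78 → 0 °C
Reagents that add atoms: N-phenylbis(trifluoromethanesulfonimide), O=S(=O)(N(c1ccccc1)S(=O)(=O)C(F)(F)F)C(F)(F)F
Why: The axial C4–H is the only acidic hydrogen of the enone (C2 is vinylic, the γ-carbon C10 is quaternary), so the cross-conjugated dienolate forms regiospecifically and is trapped as the dienyl triflate.

Step 15
Reactants: 17 9α-(tert-butyldimethylsilyloxy)-8α-(triethylsilyloxy)-6β-(trimethylsilyloxy)-5αH-eudesma-1,3-dien-3-yl trifluoromethanesulfonate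
Product: 19 9α-(tert-butyldimethylsilyloxy)-8α-(triethylsilyloxy)-5αH-eudesma-1,3-dien-6β-ol, via TMS-protected diene 18 (not isolated)
Conditions: Pd(OAc)2 (cat.), PPh3, HCO2H, Bu3N, DMF, 45 °C; then K2CO3, MeOH, 0 °C
Reagents that add atoms: none
Why: Palladium-catalysed formate reduction replaces the triflate by hydrogen and gives the homoannular C1=C2–C3=C4 diene; mild methanolysis then removes only the trimethylsilyl ether.

Step 16
Reactants: 19 9α-(tert-butyldimethylsilyloxy)-8α-(triethylsilyloxy)-5αH-eudesma-1,3-dien-6β-ol
Product: 20 (1(10)E,2Z,4E)-9-(tert-butyldimethylsilyloxy)-8-(triethylsilyloxy)germacra-1(10),2,4-trien-6-ol (C6–C9 as in 19)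
Conditions: hν (254 nm, low-pressure Hg lamp, quartz), degassed Et2O–MeOH, −40 °C, to the photostationary state; solution kept cold
Reagents that add atoms: none
Why: Excitation of the s-cis diene of ring A triggers a conrotatory 6π electrocyclic ring opening that cleaves the C5–C10 σ-bond and creates the C1=C10 and C4=C5 π-bonds, while C2=C3 stays cis. The closest known reaction type is the photochemical opening of trans-fused hexalin 1,3-dienes to (E,Z,E)-cyclodeca-1,3,5-trienes. The ten-membered ring is not closed by bond formation; it is released when the bond shared by the two six-membered rings breaks, so no ring-closure mode and no entropic penalty apply. No stereocentre is created: C5 and C10 are converted into alkene geometry, and C6–C9 lie outside the chromophore and are untouched. The selectivity needed is geometric and is secured by the trans fusion, because under conrotation the axial H5 and C10 methyl turn inward while the C5–C6 and C10–C9 bonds turn outward, giving E at both new alkenes. The opposite conrotatory sense would force the C6–C9 tether through the triene. The reaction is photoreversible, so it is stopped at the photostationary state before secondary photoproducts build up, and the solution is carried on cold because warming would allow thermal disrotatory reclosure to the cis-fused isomer.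

Step 17
Reactants: 20 (1(10)E,2Z,4E)-9-(tert-butyldimethylsilyloxy)-8-(triethylsilyloxy)germacra-1(10),2,4-trien-6-ol
Product: 21 (1(10)E,4E)-9-(tert-butyldimethylsilyloxy)-8-(triethylsilyloxy)germacra-1(10),4-dien-6-ol
Conditions: KO2CN=NCO2K, AcOH, MeOH–Et2O, −40 → −15 °C, on the cold photolysate; unchanged 19 recovered by chromatography and re-irradiated
Reagents that add atoms: none
Why: Diimide transfers two hydrogens in a concerted syn fashion and prefers the least substituted alkene, here the strained cis-disubstituted C2=C3. The two E-trisubstituted alkenes and the cyclohexadiene of unreacted 19 should react much more slowly.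

Step 18
Reactants: 21 (1(10)E,4E)-9-(tert-butyldimethylsilyloxy)-8-(triethylsilyloxy)germacra-1(10),4-dien-6-ol
Product: 22 (4R,5R)-9-(tert-butyldimethylsilyloxy)-4,5-epoxy-8-(triethylsilyloxy)germacr-1(10)E-en-6-ol
Conditions: mCPBA (1.05 equiv), NaHCO3, CH2Cl2, −20 → 0 °C
Reagents that add atoms: 3-chloroperoxybenzoic acid, OOC(=O)c1cccc(Cl)c1
Why: Hydroxyl-directed (Henbest-type) peracid epoxidation; in the ring conformer with H6 eclipsing the C4 methyl the C6 hydroxyl lies on the outer face of C4=C5 at the dihedral angle that suits hydrogen-bonded delivery, while the ring blocks the inner face, so the epoxide should form threo to the C6 oxygen. The C1=C10 alkene is deactivated and shielded by the neighbouring silyl ether, and the bicarbonate buffer suppresses transannular opening.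

Step 19
Reactants: 22 (4R,5R)-9-(tert-butyldimethylsilyloxy)-4,5-epoxy-8-(triethylsilyloxy)germacr-1(10)E-en-6-ol
Product: 23 (4R,5R)-9-(tert-butyldimethylsilyloxy)-4,5-epoxy-8-(triethylsilyloxy)germacr-1(10)E-en-6-yl acetate
Conditions: Ac2O, Et3N, DMAP, CH2Cl2, 0 °C → rt
Reagents that add atoms: acetic anhydride, CC(=O)OC(C)=O
Why: DMAP-catalysed acylation of the only free hydroxyl under basic conditions that the epoxide tolerates.

Step 20
Reactants: 23 (4R,5R)-9-(tert-butyldimethylsilyloxy)-4,5-epoxy-8-(triethylsilyloxy)germacr-1(10)E-en-6-yl acetate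
Product: 24 (4R,5R)-9-(tert-butyldimethylsilyloxy)-4,5-epoxy-8-hydroxygermacr-1(10)E-en-6-yl acetate
Conditions: HF·pyridine, pyridine, THF, 0 °C
Reagents that add atoms: none
Why: Selective desilylation; buffered fluoride cleaves the triethylsilyl ether much faster than the tert-butyldimethylsilyl ether, and the excess pyridine protects the epoxide from acid.

Step 21
Reactants: 24 (4R,5R)-9-(tert-butyldimethylsilyloxy)-4,5-epoxy-8-hydroxygermacr-1(10)E-en-6-yl acetate
Product: 25 (4R,5R)-6-acetoxy-9-(tert-butyldimethylsilyloxy)-4,5-epoxygermacr-1(10)E-en-8-yl (E)-2-methylbut-2-enoate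
Conditions: tiglic acid, 2,4,6-trichlorobenzoyl chloride, Et3N, toluene, rt; then DMAP, 40 °C
Reagents that add atoms: (E)-2-methylbut-2-enoic acid (tiglic acid), C/C=C(\C)C(=O)O
Why: Yamaguchi esterification through the mixed anhydride acylates the hindered C8 hydroxyl; the tiglate is the thermodynamically stable E isomer and should not isomerise.

Step 22
Reactants: 25 (4R,5R)-6-acetoxy-9-(tert-butyldimethylsilyloxy)-4,5-epoxygermacr-1(10)E-en-8-yl (E)-2-methylbut-2-enoate
Product: 26 (4R,5R,6S,7S,8S,9R)-6-acetoxy-4,5-epoxy-9-hydroxygermacr-1(10)E-en-8-yl (E)-2-methylbut-2-enoate (target)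
Conditions: Bu4NF, AcOH (1:1), THF, 0 °C → rt
Reagents that add atoms: none
Why: Fluoride cleavage of the remaining silyl ether; buffering with acetic acid keeps the liberated C9 alkoxide protonated, so that the C8 tiglate should not migrate and the epoxide should not open.

## Compound list

1 | (R)-(−)-carvone, (5R)-2-methyl-5-(prop-1-en-2-yl)cyclohex-2-en-1-one | CC1=CC[C@H](CC1=O)C(C)=C | starting material
2 | (R)-carvotanacetone, (5R)-2-methyl-5-(propan-2-yl)cyclohex-2-en-1-one | CC1=CC[C@H](CC1=O)C(C)C | intermediate
3 | pent-1-en-3-one (ethyl vinyl ketone) | CCC(=O)C=C | starting material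
4 | (Z)-3-(tert-butyldimethylsilyloxy)penta-1,3-diene | C=C/C(O[Si](C)(C)C(C)(C)C)=C/C | intermediate
5 | cis-fused 3-(tert-butyldimethylsilyloxy)-5βH-eudesm-2-en-9-one (4α-methyl, 7β-isopropyl, 10β-methyl) | C1[C@H](C(C)C)C[C@H]2[C@@H](C)C(O[Si](C)(C)C(C)(C)C)=CC[C@@]2(C)C1=O | intermediate
6 | 3-(tert-butyldimethylsilyloxy)-5βH-eudesma-2,8-dien-9-yl trifluoromethanesulfonate | FC(F)(F)S(=O)(=O)OC1=C[C@H](C(C)C)C[C@H]2[C@@H](C)C(O[Si](C)(C)C(C)(C)C)=CC[C@@]12C | intermediate
7 | 3-(tert-butyldimethylsilyloxy)-5βH-eudesma-2,8-diene | C1=C[C@H](C(C)C)C[C@H]2[C@@H](C)C(O[Si](C)(C)C(C)(C)C)=CC[C@@]12C | intermediate (not isolated)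
8 | cis-fused 5βH-eudesm-8-en-3-one (4α-methyl drawn) | C1=C[C@H](C(C)C)C[C@H]2[C@@H](C)C(=O)CC[C@@]12C | intermediate
9 | eudesma-1,4,8-trien-3-one (7β-isopropyl, 10β-methyl) | C1=C[C@H](C(C)C)CC2=C(C)C(=O)C=C[C@@]12C | intermediate
10 | 8α,9α-dihydroxyeudesma-1,4-dien-3-one | O[C@H]1[C@H](C(C)C)CC2=C(C)C(=O)C=C[C@@]2(C)[C@H]1O | intermediate
11 | 9α-hydroxy-8α-(triethylsilyloxy)eudesma-1,4-dien-3-one | CC[Si](CC)(CC)O[C@H]1[C@H](C(C)C)CC2=C(C)C(=O)C=C[C@@]2(C)[C@H]1O | intermediate
12 | 9α-(tert-butyldimethylsilyloxy)-8α-(triethylsilyloxy)eudesma-1,4-dien-3-one | CC[Si](CC)(CC)O[C@H]1[C@H](C(C)C)CC2=C(C)C(=O)C=C[C@@]2(C)[C@H]1O[Si](C)(C)C(C)(C)C | intermediate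
13 | 9α-(tert-butyldimethylsilyloxy)-8α-(triethylsilyloxy)eudesma-1,4-diene-3,6-dione | CC[Si](CC)(CC)O[C@H]1[C@H](C(C)C)C(=O)C2=C(C)C(=O)C=C[C@@]2(C)[C@H]1O[Si](C)(C)C(C)(C)C | intermediate
14 | trans-fused 9α-(tert-butyldimethylsilyloxy)-8α-(triethylsilyloxy)-5αH-eudesm-1-ene-3,6-dione (4α-methyl drawn) | CC[Si](CC)(CC)O[C@H]1[C@H](C(C)C)C(=O)[C@@H]2[C@@H](C)C(=O)C=C[C@@]2(C)[C@H]1O[Si](C)(C)C(C)(C)C | intermediate
15 | 9α-(tert-butyldimethylsilyloxy)-6β-hydroxy-8α-(triethylsilyloxy)-5αH-eudesm-1-en-3-one | CC[Si](CC)(CC)O[C@H]1[C@H](C(C)C)[C@H](O)[C@@H]2[C@@H](C)C(=O)C=C[C@@]2(C)[C@H]1O[Si](C)(C)C(C)(C)C | intermediate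
16 | 9α-(tert-butyldimethylsilyloxy)-8α-(triethylsilyloxy)-6β-(trimethylsilyloxy)-5αH-eudesm-1-en-3-one | CC[Si](CC)(CC)O[C@H]1[C@H](C(C)C)[C@H](O[Si](C)(C)C)[C@@H]2[C@@H](C)C(=O)C=C[C@@]2(C)[C@H]1O[Si](C)(C)C(C)(C)C | intermediate
17 | 9α-(tert-butyldimethylsilyloxy)-8α-(triethylsilyloxy)-6β-(trimethylsilyloxy)-5αH-eudesma-1,3-dien-3-yl trifluoromethanesulfonate | CC[Si](CC)(CC)O[C@H]1[C@H](C(C)C)[C@H](O[Si](C)(C)C)[C@@H]2C(C)=C(OS(=O)(=O)C(F)(F)F)C=C[C@@]2(C)[C@H]1O[Si](C)(C)C(C)(C)C | intermediate
18 | 9α-(tert-butyldimethylsilyloxy)-8α-(triethylsilyloxy)-6β-(trimethylsilyloxy)-5αH-eudesma-1,3-diene | CC[Si](CC)(CC)O[C@H]1[C@H](C(C)C)[C@H](O[Si](C)(C)C)[C@@H]2C(C)=CC=C[C@@]2(C)[C@H]1O[Si](C)(C)C(C)(C)C | intermediate (not isolated)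
19 | 9α-(tert-butyldimethylsilyloxy)-8α-(triethylsilyloxy)-5αH-eudesma-1,3-dien-6β-ol (key-step precursor) | CC[Si](CC)(CC)O[C@H]1[C@H](C(C)C)[C@H](O)[C@@H]2C(C)=CC=C[C@@]2(C)[C@H]1O[Si](C)(C)C(C)(C)C | intermediate
20 | (1(10)E,2Z,4E)-9-(tert-butyldimethylsilyloxy)-8-(triethylsilyloxy)germacra-1(10),2,4-trien-6-ol (key-step product) | CC[Si](CC)(CC)O[C@H]1[C@H](C(C)C)[C@H](O)/C=C(\C)/C=C\C=C(/C)[C@H]1O[Si](C)(C)C(C)(C)C | intermediate
21 | (1(10)E,4E)-9-(tert-butyldimethylsilyloxy)-8-(triethylsilyloxy)germacra-1(10),4-dien-6-ol | CC[Si](CC)(CC)O[C@H]1[C@H](C(C)C)[C@H](O)/C=C(\C)CC/C=C(\C)[C@H]1O[Si](C)(C)C(C)(C)C | intermediate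
22 | (4R,5R)-9-(tert-butyldimethylsilyloxy)-4,5-epoxy-8-(triethylsilyloxy)germacr-1(10)E-en-6-ol | CC[Si](CC)(CC)O[C@H]1[C@H](C(C)C)[C@H](O)[C@H]2O[C@]2(C)CC/C=C(\C)[C@H]1O[Si](C)(C)C(C)(C)C | intermediate
23 | (4R,5R)-9-(tert-butyldimethylsilyloxy)-4,5-epoxy-8-(triethylsilyloxy)germacr-1(10)E-en-6-yl acetate | CC[Si](CC)(CC)O[C@H]1[C@H](C(C)C)[C@H](OC(C)=O)[C@H]2O[C@]2(C)CC/C=C(\C)[C@H]1O[Si](C)(C)C(C)(C)C | intermediate
24 | (4R,5R)-9-(tert-butyldimethylsilyloxy)-4,5-epoxy-8-hydroxygermacr-1(10)E-en-6-yl acetate | O[C@H]1[C@H](C(C)C)[C@H](OC(C)=O)[C@H]2O[C@]2(C)CC/C=C(\C)[C@H]1O[Si](C)(C)C(C)(C)C | intermediate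
25 | (4R,5R)-6-acetoxy-9-(tert-butyldimethylsilyloxy)-4,5-epoxygermacr-1(10)E-en-8-yl (E)-2-methylbut-2-enoate | C/C=C(\C)C(=O)O[C@H]1[C@H](C(C)C)[C@H](OC(C)=O)[C@H]2O[C@]2(C)CC/C=C(\C)[C@H]1O[Si](C)(C)C(C)(C)C | intermediate
26 | (4R,5R,6S,7S,8S,9R)-6-acetoxy-4,5-epoxy-9-hydroxygermacr-1(10)E-en-8-yl (E)-2-methylbut-2-enoate (CNP0163041.1) | C/C=C(\C)C(=O)O[C@H]1[C@H](C(C)C)[C@H](OC(C)=O)[C@H]2O[C@]2(C)CC/C=C(\C)[C@H]1O | target

## Step count and least certain steps

Total: 22 steps. Longest linear sequence: 21 steps (steps 1 and 3–22, from 1 to 26); step 2 is a one-step branch.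

**Step 16 (key step).** The photochemical opening may fall short for three reasons: the photostationary state may lie on the side of the diene, the triene may be consumed by further photoreactions (alkene isomerisation, further electrocyclisation) on prolonged irradiation, and it may reclose thermally by the disrotatory path to the cis-fused hexalin if the solution warms. The last two also endanger step 17, where the hydrogen transfer must outrun reclosure and must not touch recovered 19. Fallback: interception instead of accumulation. Setting out from 19, the irradiation is run in continuous flow (thin quartz or fluoropolymer coil at −40 °C, short residence time) and the effluent is discharged directly into the cold diimide mixture of step 17, or into H2 over skeletal nickel (Raney Ni) at −20 °C. The triene is then never re-irradiated or warmed, and the route is rejoined at 21; unchanged 19 is separated and recirculated. No new compound is involved.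

**Step 3.** The aluminium Lewis acid may strip the silyl group from the product, or the reaction may stop at the Mukaiyama–Michael stage, so that the ring A carbonyl is no longer masked when the C9 ketone has to be enolised; facial selectivity may also erode at higher temperature. Fallback: a ketal serves as the mask in place of the silyl enol ether. Setting out from 2 and 4, the cycloaddition (or the two-stage Michael sequence to the same skeleton) is worked up with aqueous acid, which should give cis-fused 5βH-eudesmane-3,9-dione F1 as the unmasked adduct. The unhindered C3 carbonyl of F1 is ketalised selectively with ethylene glycol and an acid catalyst to 3,3-ethylenedioxy-5βH-eudesman-9-one F2 while the neopentyl C9 ketone is left alone. Triflation of F2 as in step 4 gives 3,3-ethylenedioxy-5βH-eudesm-8-en-9-yl trifluoromethanesulfonate F3 and formate reduction of F3 as in step 5 gives 3,3-ethylenedioxy-5βH-eudesm-8-ene F4 from which aqueous acid removes the ketal, so that the route is rejoined at 8.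

**Step 6.** The second dehydrogenation, toward the tetrasubstituted C4=C5 bond, may lag, while the hot oxidant may dehydrogenate further along the vinylogous C6–C7 positions. Fallback: two regiodefined stages. Setting out from 7 (isolated by omitting the acid treatment of step 5), Saegusa–Ito oxidation with Pd(OAc)2 in MeCN gives cis-fused 5βH-eudesma-1,8-dien-3-one F5 with the C1=C2 bond placed by the position of the enol ether. N,O-Bis(trimethylsilyl)trifluoroacetamide in toluene then converts F5 into 3-(trimethylsilyloxy)-5βH-eudesma-1,3,8-triene F6 and DDQ abstracts the allylic C5 hydride of F6 to introduce C4=C5, so that the route is rejoined at 9.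

**Step 10.** Radical oxidation may be slow at the hindered C6, and the C8 silyloxy group, which is β to the new C6 carbonyl, may be eliminated under the basic peroxide conditions. Fallback: ionic γ-oxidation. Setting out from 12, TBSOTf and Et3N give the cross-conjugated trienol ether 3,9α-bis(tert-butyldimethylsilyloxy)-8α-(triethylsilyloxy)eudesma-1,3,5-triene F7 by γ-deprotonation at C6. Dimethyldioxirane at −40 °C attacks the electron-rich C6 terminus of F7 in a vinylogous Rubottom oxidation and should give, after loss of the enol silyl group on work-up, 9α-(tert-butyldimethylsilyloxy)-6β-hydroxy-8α-(triethylsilyloxy)eudesma-1,4-dien-3-one F8 (drawn as the 6β epimer; either C6 epimer serves). MnO2 oxidises the allylic alcohol of F8 and the route is rejoined at 13.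

**Step 12.** Borohydride may also reduce the enone (1,2 or 1,4), or attack C6 from the β-face. Fallback: reduce both carbonyls, then reoxidise one. Setting out from 14, NaBH4 with CeCl3 in MeOH reduces both carbonyls to 9α-(tert-butyldimethylsilyloxy)-8α-(triethylsilyloxy)-5αH-eudesm-1-ene-3β,6β-diol F9 (either C3 epimer serves). MnO2 then oxidises only the allylic C3 alcohol of F9 and the route is rejoined at 15.

**Step 18.** The oxidant may react through the other ring conformer and give the epoxide on the opposite face, may also attack C1=C10, or the 3-chlorobenzoic acid formed may trigger transannular cyclisation. Fallback: metal-bound delivery in place of hydrogen-bond delivery. Setting out from 21, VO(acac)2 (cat.) with anhydrous t-BuOOH in CH2Cl2 at 0 °C binds the oxidant to the C6 alkoxide, the only site that can carry it, so that C1=C10 cannot compete and no carboxylic acid is present; the route is rejoined at 22. No new compound is involved.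

## Further compounds

F0 | step 16 | none | none
F1 | step 3 | cis-fused 5βH-eudesmane-3,9-dione | C1[C@H](C(C)C)C[C@H]2[C@@H](C)C(=O)CC[C@@]2(C)C1=O
F2 | step 3 | 3,3-ethylenedioxy-5βH-eudesman-9-one | C1[C@H](C(C)C)C[C@H]2[C@@H](C)C3(OCCO3)CC[C@@]2(C)C1=O
F3 | step 3 | 3,3-ethylenedioxy-5βH-eudesm-8-en-9-yl trifluoromethanesulfonate | FC(F)(F)S(=O)(=O)OC1=C[C@H](C(C)C)C[C@H]2[C@@H](C)C3(OCCO3)CC[C@@]12C
F4 | step 3 | 3,3-ethylenedioxy-5βH-eudesm-8-ene | C1=C[C@H](C(C)C)C[C@H]2[C@@H](C)C3(OCCO3)CC[C@@]12C
F5 | step 6 | cis-fused 5βH-eudesma-1,8-dien-3-one | C1=C[C@H](C(C)C)C[C@H]2[C@@H](C)C(=O)C=C[C@@]12C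
F6 | step 6 | 3-(trimethylsilyloxy)-5βH-eudesma-1,3,8-triene | C1=C[C@H](C(C)C)C[C@H]2C(C)=C(O[Si](C)(C)C)C=C[C@@]12C
F7 | step 10 | 3,9α-bis(tert-butyldimethylsilyloxy)-8α-(triethylsilyloxy)eudesma-1,3,5-triene | CC[Si](CC)(CC)O[C@H]1[C@H](C(C)C)C=C2C(C)=C(O[Si](C)(C)C(C)(C)C)C=C[C@@]2(C)[C@H]1O[Si](C)(C)C(C)(C)C
F8 | step 10 | 9α-(tert-butyldimethylsilyloxy)-6β-hydroxy-8α-(triethylsilyloxy)eudesma-1,4-dien-3-one | CC[Si](CC)(CC)O[C@H]1[C@H](C(C)C)[C@H](O)C2=C(C)C(=O)C=C[C@@]2(C)[C@H]1O[Si](C)(C)C(C)(C)C
F9 | step 12 | 9α-(tert-butyldimethylsilyloxy)-8α-(triethylsilyloxy)-5αH-eudesm-1-ene-3β,6β-diol | CC[Si](CC)(CC)O[C@H]1[C@H](C(C)C)[C@H](O)[C@@H]2[C@@H](C)[C@H](O)C=C[C@@]2(C)[C@H]1O[Si](C)(C)C(C)(C)C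
F0 | step 18 | none | none
A1 | alternative 1 | 8-O-destigloyl target (C8,C9-diol) | O[C@H]1[C@H](C(C)C)[C@H](OC(C)=O)[C@H]2O[C@]2(C)CC/C=C(\C)[C@H]1O
A2 | alternative 1 | seco-dialdehyde (C8 aldehyde, C9 enal) | O=C[C@H](C(C)C)[C@H](OC(C)=O)[C@H]1O[C@]1(C)CC/C=C(\C)C=O
A3 | alternative 2 | cyclodec-1(10)-yn-6-one with C4/C5 acetonide, C8 OPMB, C9 OTBS | COc5ccc(cc5)CO[C@H]1[C@H](C(C)C)C(=O)[C@@H]2OC(C)(C)O[C@]2(C)CCC#C[C@H]1O[Si](C)(C)C(C)(C)C
A4 | alternative 2 | bicyclic C1,C6-epoxy C10-ketone (either epoxide face; both epoxide carbons lose their configuration) | COc1ccc(cc1)CO[C@H]2[C@H](C(C)C)C34OC3(CC[C@@]5(C)OC(C)(C)O[C@@H]45)C(=O)[C@H]2O[Si](C)(C)C(C)(C)C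
A5 | alternative 3 | (1(10)Z,4E)-cyclodecadienyl C10 triflate with the C6–C9 stereotetrad | COc3ccc(cc3)CO[C@H]1[C@H](C(C)C)[C@H](O[Si](CC)(CC)CC)/C=C(\C)CC/C=C(\OS(=O)(=O)C(F)(F)F)[C@H]1OCc4ccc5ccccc5c4
A6 | alternative 3 | trans-1-vinyl-2-isopropenylcyclohexanol with the C6–C9 stereotetrad | COc1ccc(cc1)CO[C@H]2[C@H](C(C)C)[C@H](O[Si](CC)(CC)CC)[C@H](C(C)=C)[C@@](O)(C=C)[C@H]2OCc3ccc4ccccc4c3
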